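## Retrosynthetic overview

1. Target ⇐ alkyne C-desilylation ⇐ oxocane made last, by chloronium-triggered ring expansion of a 2,5-cis tetrahydrofuran through a bicyclic oxonium ion (forms O–C6, C7–Cl and C9–Cl together).
2. Tetrahydrofuran (first heterocycle) ⇐ bromoetherification of an acyclic 6Z,12Z-diene carrying a silyl group on O9 and the acetate on O10 (forms O–C12 and C13–Br).
3. Diene ⇐ two Z-selective Wittig reactions (propyl ylide for C12=C13, a C1–C6 enyne ylide for C6=C7) on a C7–C12 lactol-aldehyde.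
4. Lactol-aldehyde ⇐ ozonolysis of mono-silylated cis-cyclohex-4-ene-1,2-diol ⇐ key step: catalytic enantioselective monosilylation that breaks the mirror symmetry of the meso diol (sets C9/C10; every other centre is relayed from them).
5. meso-Diol ⇐ cyclohexa-1,4-diene ⇐ Birch reduction of benzene. Ring order: carbocycle cleaved, tetrahydrofuran closed, then expanded to the oxocane.

Assumption: carbon numbers C1–C15 are those of the acetogenin chain (C1 alkyne CH, C6 and C12 the ring O–CH carbons, C15 the methyl); in this numbering the target is 3E,6S,7S,9S,10S,12R,13R with a 2,8-trans oxocane.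

Assumption: the antipode of the silylation catalyst (from L- or D-tert-leucine) is used that silylates the hydroxyl on the future C9, giving (1S,2R)-4.

## Route

Step 1
Reactants: 1 benzene
Product: 2 cyclohexa-1,4-diene
Conditions: Li, NH3(l), EtOH, Et2O, −78 → −33 °C
Reagents that add atoms: none
Why: Birch reduction stops at the unconjugated 1,4-diene, breaking the aromaticity of benzene and turning its six carbons into C7–C12 with the two aldehyde termini masked as one ring alkene; no stereocentre.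

Step 2
Reactants: 2 cyclohexa-1,4-diene
Product: 3 cis-cyclohex-4-ene-1,2-diol (meso, 1R,2S)
Conditions: OsO4 (0.5 mol %), N-methylmorpholine N-oxide (0.4 equiv, diene in excess), acetone/H2O 4:1, 0 °C → rt
Reagents that add atoms: OsO4 (catalytic oxygen carrier) O=[Os](=O)(=O)=O; N-methylmorpholine N-oxide C[N+]1([O-])CCOCC1; water O
Why: Upjohn syn-dihydroxylation with the diene in excess oxidises one alkene only, and suprafacial osmate addition gives the cis (meso) diol, fixing the erythro C9/C10 relationship.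

Step 3
Reactants: 3 cis-cyclohex-4-ene-1,2-diol
Product: 4 (1S,2R)-2-[(tert-butyldimethylsilyl)oxy]cyclohex-4-en-1-ol
Conditions: t-BuMe2SiCl (2.0 equiv), i-Pr2NEt (1.25 equiv), (S)-N-[(R)-3,3-dimethylbutan-2-yl]-3,3-dimethyl-2-{[(1-methyl-1H-imidazol-2-yl)methyl]amino}butanamide or its enantiomer (0.3 equiv), THF, −40 °C, 72 h
Reagents that add atoms: tert-butyldimethylsilyl chloride CC(C)(C)[Si](C)(C)Cl
Why: Catalytic enantioselective silylation of a meso 1,2-diol (the key symmetry-breaking step), in which the hydrogen-bonding imidazole catalyst delivers the silyl chloride to one enantiotopic hydroxyl, sets C9 (R) and C10 (S) and leaves the single free OH that later tells the two chain ends apart.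

Step 4
Reactants: 4 (1S,2R)-2-[(tert-butyldimethylsilyl)oxy]cyclohex-4-en-1-ol
Product: 6 2-[(2S,3R)-3-[(tert-butyldimethylsilyl)oxy]-5-hydroxyoxolan-2-yl]acetaldehyde (anomer mixture), via ozonide 5 (not isolated)
Conditions: O3, CH2Cl2, −78 °C; then Me2S, −78 °C → rt
Reagents that add atoms: ozone [O-][O+]=O
Why: Ozonolysis with reductive work-up cleaves the ring to the C7/C12 dialdehyde, and only the free C10–OH can close a five-membered lactol (onto C7), so C12 is left as the one free aldehyde and the termini are differentiated without extra protecting-group steps; stereocentres untouched.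

Step 5
Reactants: 6 2-[(2S,3R)-3-[(tert-butyldimethylsilyl)oxy]-5-hydroxyoxolan-2-yl]acetaldehyde; 7 propyltriphenylphosphonium bromide
Product: 9 (4R,5S)-4-[(tert-butyldimethylsilyl)oxy]-5-[(2Z)-pent-2-en-1-yl]oxolan-2-ol, via propylidene ylide 8 (not isolated)
Conditions: 7 (2.2 equiv), NaN(SiMe3)2 (2.1 equiv), THF, 0 °C; then 6, −78 °C, 30 min; AcOH quench at −78 °C
Reagents that add atoms: none
Why: Wittig olefination with a non-stabilised ylide gives the Z C12=C13 alkene through the kinetic cis-oxaphosphetane, and at −78 °C only the free aldehyde reacts while the lactol (deprotonated by the second equivalent of ylide) stays closed.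

Step 6
Reactants: 10 (2E)-pent-2-en-4-yn-1-ol
Product: 13 (2E)-5-(trimethylsilyl)pent-2-en-4-yn-1-ol, via dimagnesium salt 11 (not isolated), via bis-silyl ether 12 (not isolated)
Conditions: EtMgBr (2.2 equiv), THF, 0 °C → rt; Me3SiCl (2.3 equiv), 0 °C → rt; then 1 M aq. HCl, rt
Reagents that add atoms: chlorotrimethylsilane C[Si](C)(C)Cl
Why: Double deprotonation (alkoxide and acetylide) and silylation, then hydrolysis of the labile O–Si bond, leaves the C-silylated enynol (alkyne protection); no stereocentre.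

Step 7
Reactants: 13 (2E)-5-(trimethylsilyl)pent-2-en-4-yn-1-ol
Product: 14 [(3E)-5-bromopent-3-en-1-yn-1-yl]trimethylsilane
Conditions: CBr4 (1.2 equiv), PPh3 (1.25 equiv), CH2Cl2, −20 → 0 °C
Reagents that add atoms: tetrabromomethane BrC(Br)(Br)Br
Why: Appel bromination converts the primary allylic alcohol into the bromide under neutral conditions without touching the E-enyne.

Step 8
Reactants: 14 [(3E)-5-bromopent-3-en-1-yn-1-yl]trimethylsilane; 15 methyltriphenylphosphonium bromide
Product: 17 [(3E)-6-(trimethylsilyl)hex-3-en-5-yn-1-yl]triphenylphosphonium bromide, via methylene ylide 16 (not isolated)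
Conditions: 15 (1.0 equiv), NaN(SiMe3)2 (1.0 equiv), THF, 0 °C; then added to 14 (1.3 equiv), toluene/THF, −78 → 0 °C
Reagents that add atoms: none
Why: C-alkylation of methylenetriphenylphosphorane (SN2 at the primary allylic carbon) adds the C6 carbon and gives the homologated phosphonium salt directly, and its precipitation limits transylidation.

Step 9
Reactants: 9 (4R,5S)-4-[(tert-butyldimethylsilyl)oxy]-5-[(2Z)-pent-2-en-1-yl]oxolan-2-ol; 17 [(3E)-6-(trimethylsilyl)hex-3-en-5-yn-1-yl]triphenylphosphonium bromide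
Product: 20 (3E,6Z,9R,10S,12Z)-9-[(tert-butyldimethylsilyl)oxy]-1-(trimethylsilyl)pentadeca-3,6,12-trien-1-yn-10-yl acetate, via enyne ylide 18 (not isolated), via alcohol 19 (not isolated)
Conditions: 17 (2.6 equiv), NaN(SiMe3)2 (2.5 equiv), THF, −78 °C; 9, −78 → −10 °C; then Ac2O (6 equiv), DMAP (0.2 equiv), −10 → 0 °C
Reagents that add atoms: acetic anhydride CC(=O)OC(C)=O
Why: Wittig olefination of the lactol through its open hydroxy-aldehyde form gives the Z C6=C7 alkene and liberates the C10 alkoxide, which is acetylated in the same flask; C9 and C10 are not touched.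

Step 10
Reactants: 20 (3E,6Z,9R,10S,12Z)-9-[(tert-butyldimethylsilyl)oxy]-1-(trimethylsilyl)pentadeca-3,6,12-trien-1-yn-10-yl acetate
Product: 21 (2R,3S,5R)-5-[(1R)-1-bromopropyl]-2-[(2Z,5E)-8-(trimethylsilyl)octa-2,5-dien-7-yn-1-yl]oxolan-3-yl acetate
Conditions: N-bromosuccinimide (1.1 equiv), MeCN, −30 → 0 °C, dark
Reagents that add atoms: N-bromosuccinimide O=C1CCC(=O)N1Br
Why: Bromoetherification with the silyl ether as nucleophile (Bartlett-type haloetherification through an O-silyl oxonium ion) closes O9 onto the C12=C13 bromonium ion 5-exo with anti addition across the Z-alkene (12R,13R, threo), and the bulky group on oxygen must sit trans to both ring substituents before it is lost to succinimide, which enforces the 2,5-cis ring; the acetate keeps O10 from cyclising.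

Step 11
Reactants: 21 (2R,3S,5R)-5-[(1R)-1-bromopropyl]-2-[(2Z,5E)-8-(trimethylsilyl)octa-2,5-dien-7-yn-1-yl]oxolan-3-yl acetate
Product: 23 (2R,4S,5S,7S,8S)-2-[(1R)-1-bromopropyl]-5,7-dichloro-8-[(2E)-5-(trimethylsilyl)pent-2-en-4-yn-1-yl]oxocan-4-yl acetate, via oxonium salt 22 (not isolated)
Conditions: Et2SCl·SbCl6 (1.05 equiv), EtNO2/CH2Cl2, −78 °C, 5 min; then n-Bu4NCl (3 equiv), −78 → −40 °C
Reagents that add atoms: chlorodiethylsulfonium hexachloroantimonate CC[S+](Cl)CC.Cl[Sb-](Cl)(Cl)(Cl)(Cl)Cl; tetrabutylammonium chloride CCCC[N+](CCCC)(CCCC)CCCC.[Cl-]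
Why: Proposed new method: the chloronium ion formed at the electron-rich C6=C7 Z-alkene is opened 5-endo by the ring oxygen (anti addition, with the side chain and Cl on the convex face of the cis-fused 1-oxoniabicyclo[3.3.0]octane, giving 6S,7S) and chloride then opens the oxonium at bridgehead C9 with inversion (9S), expanding the ring to the 2,8-trans oxocane, the closest known reactions being Et2SBr·SbCl5Br-triggered ring expansions of tetrahydrofurans through bicyclic oxonium ions and chloride openings of preformed Laurencia-type oxonium ions, with the C9 preference resting on C6 and C12 each bearing a β-halogen and an exocyclic branch while low temperature and immediate chloride keep the acetate from participating.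

Step 12
Reactants: 23 (2R,4S,5S,7S,8S)-2-[(1R)-1-bromopropyl]-5,7-dichloro-8-[(2E)-5-(trimethylsilyl)pent-2-en-4-yn-1-yl]oxocan-4-yl acetate
Product: 24 (2R,4S,5S,7S,8S)-2-[(1R)-1-bromopropyl]-5,7-dichloro-8-[(2E)-pent-2-en-4-yn-1-yl]oxocan-4-yl acetate (CNP0251465.3)
Conditions: n-Bu4NF (1.2 equiv), AcOH (1.2 equiv), THF, 0 °C
Reagents that add atoms: none
Why: Buffered fluoride protodesilylation of the alkynylsilane leaves the acetate, both alkyl chlorides and the bromide intact and gives the target.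

## Compound list

1 | benzene | c1ccccc1 | starting material
2 | cyclohexa-1,4-diene | C1=CCC=CC1 | intermediate
3 | cis-cyclohex-4-ene-1,2-diol (meso, 1R,2S) | O[C@H]1CC=CC[C@H]1O | intermediate
4 | (1S,2R)-2-[(tert-butyldimethylsilyl)oxy]cyclohex-4-en-1-ol | O[C@H]1CC=CC[C@H]1O[Si](C)(C)C(C)(C)C | intermediate
5 | (3S,4R)-4-[(tert-butyldimethylsilyl)oxy]-7,8,9-trioxabicyclo[4.2.1]nonan-3-ol (ozonide of 4) | O[C@H]1CC2OOC(C[C@H]1O[Si](C)(C)C(C)(C)C)O2 | intermediate
6 | 2-[(2S,3R)-3-[(tert-butyldimethylsilyl)oxy]-5-hydroxyoxolan-2-yl]acetaldehyde (anomer mixture) | O=CC[C@@H]1OC(O)C[C@H]1O[Si](C)(C)C(C)(C)C | intermediate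
7 | propyltriphenylphosphonium bromide | CCC[P+](c1ccccc1)(c1ccccc1)c1ccccc1.[Br-] | starting material
8 | propylidenetriphenylphosphorane | CCC=P(c1ccccc1)(c1ccccc1)c1ccccc1 | intermediate
9 | (4R,5S)-4-[(tert-butyldimethylsilyl)oxy]-5-[(2Z)-pent-2-en-1-yl]oxolan-2-ol (anomer mixture) | CC/C=C\C[C@@H]1OC(O)C[C@H]1O[Si](C)(C)C(C)(C)C | intermediate
10 | (2E)-pent-2-en-4-yn-1-ol | OC/C=C/C#C | starting material
11 | bromomagnesium (2E)-5-(bromomagnesio)pent-2-en-4-yn-1-olate | Br[Mg]OC/C=C/C#C[Mg]Br | intermediate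
12 | trimethyl{(3E)-5-[(trimethylsilyl)oxy]pent-3-en-1-yn-1-yl}silane | C[Si](C)(C)OC/C=C/C#C[Si](C)(C)C | intermediate
13 | (2E)-5-(trimethylsilyl)pent-2-en-4-yn-1-ol | OC/C=C/C#C[Si](C)(C)C | intermediate
14 | [(3E)-5-bromopent-3-en-1-yn-1-yl]trimethylsilane | BrC/C=C/C#C[Si](C)(C)C | intermediate
15 | methyltriphenylphosphonium bromide | C[P+](c1ccccc1)(c1ccccc1)c1ccccc1.[Br-] | starting material
16 | methylenetriphenylphosphorane | C=P(c1ccccc1)(c1ccccc1)c1ccccc1 | intermediate
17 | [(3E)-6-(trimethylsilyl)hex-3-en-5-yn-1-yl]triphenylphosphonium bromide | C[Si](C)(C)C#C/C=C/CC[P+](c1ccccc1)(c1ccccc1)c1ccccc1.[Br-] | intermediate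
18 | [(3E)-6-(trimethylsilyl)hex-3-en-5-yn-1-ylidene]triphenylphosphorane | C[Si](C)(C)C#C/C=C/CC=P(c1ccccc1)(c1ccccc1)c1ccccc1 | intermediate
19 | (3E,6Z,9R,10S,12Z)-9-[(tert-butyldimethylsilyl)oxy]-1-(trimethylsilyl)pentadeca-3,6,12-trien-1-yn-10-ol (formed as its sodium alkoxide) | C[Si](C)(C)C#C/C=C/C/C=C\C[C@@H](O[Si](C)(C)C(C)(C)C)[C@@H](O)C/C=C\CC | intermediate
20 | (3E,6Z,9R,10S,12Z)-9-[(tert-butyldimethylsilyl)oxy]-1-(trimethylsilyl)pentadeca-3,6,12-trien-1-yn-10-yl acetate | C[Si](C)(C)C#C/C=C/C/C=C\C[C@@H](O[Si](C)(C)C(C)(C)C)[C@@H](OC(C)=O)C/C=C\CC | intermediate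
21 | (2R,3S,5R)-5-[(1R)-1-bromopropyl]-2-[(2Z,5E)-8-(trimethylsilyl)octa-2,5-dien-7-yn-1-yl]oxolan-3-yl acetate | C[Si](C)(C)C#C/C=C/C/C=C\C[C@H]1O[C@@H]([C@H](Br)CC)C[C@@H]1OC(C)=O | intermediate
22 | cis-fused 1-oxoniabicyclo[3.3.0]octane hexachloroantimonate with O+ bonded to C6, C9 and C12 (6S,7S,9R,10S,12R,13R; 7-chloro, 10-acetoxy, 12-[(1R)-1-bromopropyl], 6-[(2E)-5-(trimethylsilyl)pent-2-en-4-yn-1-yl]) | C[Si](C)(C)C#C/C=C/C[C@H]1[C@@H](Cl)C[C@H]2[O+]1[C@@H]([C@H](Br)CC)C[C@@H]2OC(C)=O.Cl[Sb-](Cl)(Cl)(Cl)(Cl)Cl | intermediate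
23 | (2R,4S,5S,7S,8S)-2-[(1R)-1-bromopropyl]-5,7-dichloro-8-[(2E)-5-(trimethylsilyl)pent-2-en-4-yn-1-yl]oxocan-4-yl acetate | C[Si](C)(C)C#C/C=C/C[C@@H]1O[C@@H]([C@H](Br)CC)C[C@H](OC(C)=O)[C@@H](Cl)C[C@@H]1Cl | intermediate
24 | (2R,4S,5S,7S,8S)-2-[(1R)-1-bromopropyl]-5,7-dichloro-8-[(2E)-pent-2-en-4-yn-1-yl]oxocan-4-yl acetate | C#C/C=C/C[C@@H]1O[C@@H]([C@H](Br)CC)C[C@H](OC(C)=O)[C@@H](Cl)C[C@@H]1Cl | target

## Step count and risk

Total: 12 steps (9 in the main line from benzene, 3 for phosphonium salt 17). Longest linear sequence: 9 steps (steps 1–5 and 9–12).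

The three steps most likely to fail:

Step 11 (most at risk). Chloride may open oxonium 22 at C6 or C12 instead of C9, giving ring-contracted tetrahydrofurans, or the C10 acetate may participate.

Step 10. The silyl ether may cyclise slowly, give some 2,5-trans ring, or lose out to attack on the other alkene. The fallback sets out from 20 and comes back at 21. HF·pyridine (THF/pyridine, 0 °C) cleaves the silyl ether to (3E,6Z,9R,10S,12Z)-9-hydroxy-1-(trimethylsilyl)pentadeca-3,6,12-trien-1-yn-10-yl acetate F1, which is used at once to avoid acyl shift. Acid-catalysed benzylation (2,6-dichlorobenzyl 2,2,2-trichloroacetimidate, TfOH cat., CH2Cl2/cyclohexane, 0 °C) gives (3E,6Z,9R,10S,12Z)-9-[(2,6-dichlorobenzyl)oxy]-1-(trimethylsilyl)pentadeca-3,6,12-trien-1-yn-10-yl acetate F2. Cyclisation with 2,4,4,6-tetrabromocyclohexa-2,5-dienone (CH2Cl2, −20 °C) proceeds through the benzylic oxonium ion, the classical cis-selective variant, and gives 21 with loss of the benzyl group as its bromide.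

Step 9. The homoallylic enyne ylide 18 may eliminate, and the C10 alkoxide next to the silyl ether may trigger 1,2-silyl migration. The fallback sets out from lactol 9 (and uses bromide 14) and comes back at alcohol 19, which is acetylated as in the second stage of step 9. Dimethyl (1-diazo-2-oxopropyl)phosphonate (K2CO3, MeOH, 0 °C) converts the lactol into (4R,5S,7Z)-4-[(tert-butyldimethylsilyl)oxy]dec-7-en-1-yn-5-ol F3. Copper-mediated coupling with 14 (CuI, NaI, K2CO3, DMF, rt) gives (3E,9R,10S,12Z)-9-[(tert-butyldimethylsilyl)oxy]-1-(trimethylsilyl)pentadeca-3,12-diene-1,6-diyn-10-ol F4. Semi-hydrogenation of the dialkyl alkyne (H2, Pd/CaCO3 poisoned with Pb(OAc)2, quinoline, EtOAc; the silylated conjugated alkyne reacts far more slowly) gives 19.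

Further compounds

F1 | step 10 | (3E,6Z,9R,10S,12Z)-9-hydroxy-1-(trimethylsilyl)pentadeca-3,6,12-trien-1-yn-10-yl acetate | C[Si](C)(C)C#C/C=C/C/C=C\C[C@@H](O)[C@@H](OC(C)=O)C/C=C\CC
F2 | step 10 | (3E,6Z,9R,10S,12Z)-9-[(2,6-dichlorobenzyl)oxy]-1-(trimethylsilyl)pentadeca-3,6,12-trien-1-yn-10-yl acetate | C[Si](C)(C)C#C/C=C/C/C=C\C[C@@H](OCc1c(Cl)cccc1Cl)[C@@H](OC(C)=O)C/C=C\CC
F3 | step 9 | (4R,5S,7Z)-4-[(tert-butyldimethylsilyl)oxy]dec-7-en-1-yn-5-ol | C#CC[C@@H](O[Si](C)(C)C(C)(C)C)[C@@H](O)C/C=C\CC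
F4 | step 9 | (3E,9R,10S,12Z)-9-[(tert-butyldimethylsilyl)oxy]-1-(trimethylsilyl)pentadeca-3,12-diene-1,6-diyn-10-ol | C[Si](C)(C)C#C/C=C/CC#CC[C@@H](O[Si](C)(C)C(C)(C)C)[C@@H](O)C/C=C\CC
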